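The constants are those of an exercise, and the outcome is calculated.

In a one-step world the logarithm of [substrate] falls on a straight line in time, and I keep that logarithmic axis for these two flasks.

    substrate + reagent → first product (k1 = 11.2 M⁻¹ s⁻¹)
    reagent + first product → bis adduct (k2 = 19.3 M⁻¹ s⁻¹)
    substrate + bis adduct ⇌ idle adduct, settled at all times (K3 = 370 M⁻¹)

| setting | elm | larch |
|---|---|---|
| substrate | 1.0 mM | 1.0 mM |
| reagent | 3.00 mM | 1.20 mM |
| time | 40 s | 40 s |

* which of these there is most of at the end, counted by the substrate in it, elm (substrate / bis adduct / first product)
* which of these there is most of at the end, counted by the substrate in it, larch (substrate / bis adduct / first product)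
* how much there is at the end of the one of these that leads, in percent of the substrate charged: elm
* how much there is at the end of the one of these that leads, in percent of the substrate charged: larch

- in percentages every species weighs as the substrate in it: one idle adduct counts as two
- for bis adduct the idle adduct is counted in
- in an amount of bis adduct, one idle adduct counts as one bis adduct
- run time (elm): 40 s

With [reagent] held at its charge, larch gets k1[reagent]t/2.3 = 0.234 powers of ten, which leaves 58.4% of the substrate. But [reagent] falls, since each substrate turned over takes one reagent, so I lower the mean by 0.5 of the substrate lost. That gives 0.992 mM and then 0.193, a survival of 64.1%. This figure is the exposure in decades: k1 times mean [reagent] times time, over 2.3, the powers of ten by which step 1 has thinned the substrate.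

First product meets the same reagent with k2 larger than k1, so on this axis it thins by 1.72 times the exposure, that ratio being the selectivity factor. First product is then the survival at the exposure minus the survival at the multiplied exposure, over the factor less one. For larch that gives 24.4%, with 11.5% left for bis adduct.

The same chain for elm starts from 26.0%, lowers the mean [reagent] to 2.63 mM, and reaches 0.512 decades. That leaves substrate 30.7%, first product 24.4% and bis adduct 44.9%, a figure that also holds the substrate bound in idle adduct, since I leave step 3 out. So I commit to bis adduct leading in elm and substrate in larch.

The forecast says bis adduct at 43% for elm, less than my figure, and substrate at 63% for larch, where “the depleting reagent leaves free substrate well ahead”.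

The simulation gives bis adduct at 39.8% in elm and substrate at 63.4% in larch. Elm has not come to rest at 40 s: its substrate reads 0.500 decades against my 0.512, and at 400 s it reads 2.21, with bis adduct at 98.5%. Larch has not either: it reads 0.198 against my 0.193, and at 400 s it reads 0.578, with substrate 26.4%, bis adduct 47.1% and first product 22.4%. There reagent is down to 2.90% of its charge.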